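**Retrosynthetic overview**

1. Labels: O8 pyran oxygen; C9 hemiketal carbon; C10 CHOH; C11 ring ketone; C12 tertiary carbinol; C13=C14–C15(=O) enone; C16 CMe2; C17 CHMe; C18 ring-fusion CH; C19 CH2; ring A pyranone, ring B pyran, ring C seven-membered, ring D cyclopentenone.
2. The route rests on the α-ketol C11(=O)–C12(OH) of ring C: it is the direct product of a C11 acyl anion adding to a C12 ketone, so ring C is closed at C11–C12 by a carbene-catalysed aldehyde–ketone benzoin reaction onto a ring D 1,3-dione.
3. Late disconnections: C9–OH/C10–OH from epoxidation–hydration of a C9=C10 vinylogous ester; O8–C9 and C19–pyranone C3 from Michael addition/cyclodehydration of 4-hydroxy-5,6-dimethylpyran-2-one with a C18-methylene 1,3-diketone; C18–C19 from an iminium salt and the bis-silyl dienol ether of the C9/C11 diketone (direct methylenation of that diketone would go to C10).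
4. Early disconnections: C9–C10 by allylboration of an aldehyde (then oxidation, ketalisation, ozonolysis to the C11 aldehyde); C13–C17 by iminium-catalysed Mukaiyama–Michael addition of the silyl enol ether of 2,2-dimethylcyclopentane-1,3-dione to (E)-but-2-enal.
5. Ring order: D (bought, kept saturated) → C (key step) → D dehydrogenated → B fused onto bought ring A.

Key step: step 7

Remark: the enantiomer of the triazolium salt is chosen to be the one matched to the (13R,17R) aldehyde.

**Route**

Step 1
Reactants: 1 2,2-dimethylcyclopentane-1,3-dione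
Product: 3 3-[(tert-butyldimethylsilyl)oxy]-2,2-dimethylcyclopent-3-en-1-one, via lithium enolate 2 (not isolated)
Conditions: LDA (1.05 equiv), THF, −78 °C; then TBSCl, DMPU, −78 → 0 °C
Reagents that add atoms: tert-butyldimethylsilyl chloride, CC(C)(C)[Si](C)(C)Cl
Why: One equivalent of amide base stops at the mono-enolate of the symmetric dione (soft enolisation would run on to the bis-silyl cyclopentadiene) and O-silylation gives the enol ether whose only nucleophilic carbon is the future C13 (kinetic enolate formation and silyl trapping).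

Step 2
Reactants: 3 3-[(tert-butyldimethylsilyl)oxy]-2,2-dimethylcyclopent-3-en-1-one; 4 (E)-but-2-enal
Product: 5 (3R)-3-[(1R)-3,3-dimethyl-2,4-dioxocyclopentyl]butanal
Conditions: (2S,5S)-5-benzyl-2-tert-butyl-3-methylimidazolidin-4-one·2,4-dinitrobenzoic acid (20 mol %), tBuOH/iPrOH 5:1, H2O (2 equiv), −20 °C
Reagents that add atoms: water, O
Why: Organocatalytic Mukaiyama–Michael addition: the imidazolidinone forms the E-iminium ion of the enal, its benzyl group shields one face so that the enol ether adds to the open face and C17 is formed R, and in the open antiperiplanar transition state the ring CH2 (C14) avoids the β-methyl group, which should favour the (13R,17R) diastereomer; C13 is α to the C12 ketone, so all steps up to the key step are kept free of strong base.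

Step 3
Reactants: 5 (3R)-3-[(1R)-3,3-dimethyl-2,4-dioxocyclopentyl]butanal; 6 allylboronic acid pinacol ester
Product: 8 (4R)-4-[(2R)-4-hydroxyhept-6-en-2-yl]-2,2-dimethylcyclopentane-1,3-dione (both C9 epimers), via borate ester 7 (not isolated)
Conditions: CH2Cl2, 23 °C; then aq. NH4Cl
Reagents that add atoms: none
Why: Allylboration through a six-membered chair transition state is chemoselective for the aldehyde over the two hindered ring ketones and forms C9–C10; the C9 carbinol is formed unselectively and is erased in step 4.

Step 4
Reactants: 8 (4R)-4-[(2R)-4-hydroxyhept-6-en-2-yl]-2,2-dimethylcyclopentane-1,3-dione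
Product: 9 (4R)-2,2-dimethyl-4-[(2R)-4-oxohept-6-en-2-yl]cyclopentane-1,3-dione
Conditions: Dess–Martin periodinane, pyridine, CH2Cl2, 0 °C
Reagents that add atoms: none
Why: Dess–Martin oxidation, buffered with pyridine, gives the β,γ-unsaturated ketone without moving the allyl double bond into conjugation and without touching C13.

Step 5
Reactants: 9 (4R)-2,2-dimethyl-4-[(2R)-4-oxohept-6-en-2-yl]cyclopentane-1,3-dione
Product: 10 (4R)-4-[(2R)-1-(2-allyl-1,3-dioxolan-2-yl)propan-2-yl]-2,2-dimethylcyclopentane-1,3-dione
Conditions: TMSOCH2CH2OTMS (1.5 equiv), TMSOTf (5 mol %), CH2Cl2, −78 → −40 °C; pyridine quench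
Reagents that add atoms: 1,2-bis(trimethylsilyloxy)ethane, C[Si](C)(C)OCCO[Si](C)(C)C
Why: Noyori ketalisation at low temperature is selective for the methylene-flanked C9 ketone over the two ring ketones next to the quaternary C16, and the aprotic conditions do not shift the β,γ double bond.

Step 6
Reactants: 10 (4R)-4-[(2R)-1-(2-allyl-1,3-dioxolan-2-yl)propan-2-yl]-2,2-dimethylcyclopentane-1,3-dione
Product: 12 2-(2-{(2R)-2-[(1R)-3,3-dimethyl-2,4-dioxocyclopentyl]propyl}-1,3-dioxolan-2-yl)acetaldehyde, via ozonide 11 (not isolated)
Conditions: O3, CH2Cl2, −78 °C; then PPh3, −78 → 23 °C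
Reagents that add atoms: ozone, [O-][O+]=O
Why: Ozonolysis with reductive work-up cuts the terminal alkene to the C11 aldehyde; ketones and ketal are inert and no base is present, so the β-ketal aldehyde and C13 survive.

Step 7
Reactants: 12 2-(2-{(2R)-2-[(1R)-3,3-dimethyl-2,4-dioxocyclopentyl]propyl}-1,3-dioxolan-2-yl)acetaldehyde
Product: 13 cis-fused hydroazulene α-ketol (C9 ethylene ketal, C11 ketone, 12R tertiary OH, 13R, 17R, ring D saturated)
Conditions: cis-5a,10b-dihydro-2-(pentafluorophenyl)-4H,6H-indeno[2,1-b][1,2,4]triazolo[4,3-d][1,4]oxazinium tetrafluoroborate (15 mol %, enantiomer matched to 12), Et3N (15 mol %), toluene (0.02 M), 23 → 40 °C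
Reagents that add atoms: none
Why: The triazolylidene adds to the C11 aldehyde, proton transfer gives the enaminol (a C11 acyl anion), this attacks the C12 carbonyl, and the tertiary alkoxide expels the carbene to leave the C11 ketone beside the C12 carbinol. The closest known reaction type is the carbene-catalysed intramolecular aldehyde–ketone cross-benzoin reaction, well established for five- and six-membered rings and less common for seven. Ring C closes 7-exo-trig, helped by the fully substituted ketal carbon C9 in the tether, whereas attack at C15 would need a bridged eight-membered ring. C12 is set by C13: the five-atom tether can only reach the carbonyl face syn to the C13–C17 bond, which gives the cis fusion (OH cis to H13) and hence 12R, and the matched chiral carbene reinforces this face. The step needs cross-benzoin to beat six-ring aldol closures, homo-benzoin, Stetter addition, ketal β-elimination and C13 epimerisation. This is secured by the electrophilic ring ketones that cannot enolise toward C16, by the saturated ring D (no enone acceptor), and by an acidic N-pentafluorophenyl triazolium that needs only a catalytic weak amine base at high dilution.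

Step 8
Reactants: 13 cis-fused hydroazulene α-ketol
Product: 14 C12 triethylsilyl ether of 13
Conditions: TESOTf, 2,6-lutidine, CH2Cl2, −78 → 0 °C
Reagents that add atoms: triethylsilyl trifluoromethanesulfonate, CC[Si](CC)(CC)OS(=O)(=O)C(F)(F)F
Why: Silyl triflate with a hindered pyridine base silylates the tertiary alcohol without enolising the ketones or opening the ketal; the ether blocks retro-aldol cleavage of C12–C16 and α-ketol shifts later on and will shield the upper face of ring C in step 13.

Step 9
Reactants: 14 C12 triethylsilyl ether of 13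
Product: 15 ring D enone (C13=C14–C15=O; C9 ethylene ketal, C11 ketone, C12 OSiEt3)
Conditions: IBX (2-iodoxybenzoic acid), 4-methoxypyridine N-oxide, DMSO, 23 → 45 °C
Reagents that add atoms: none
Why: IBX dehydrogenation of a ketone to an enone: only the C15 ketone has an enolisable α-carbon (C14) with a β-hydrogen (C13–H), whereas the C11 ketone ends at the fully substituted ketal carbon C9 and cannot be desaturated, so the C13=C14 enone forms regiospecifically and C13 stops being a stereocenter.

Step 10
Reactants: 15 ring D enone ketal
Product: 16 C9/C11 β-diketone (ring D enone, C12 OSiEt3)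
Conditions: PPTS, acetone/H2O 10:1, 45 °C
Reagents that add atoms: water, O
Why: Mild acid hydrolysis (transketalisation in wet acetone) frees the C9 ketone as an enolised β-diketone while the hindered tertiary triethylsilyl ether and the enone stay intact.

Step 11
Reactants: 16 C9/C11 β-diketone
Product: 19 C18 dimethylaminomethyl β-diketone (Mannich base; both C18 epimers), via bis-silyl dienol ether 17 (not isolated), via silylated Mannich adduct 18 (not isolated)
Conditions: TMSOTf (2.3 equiv), Et3N (3.5 equiv), CH2Cl2, −20 → 0 °C; then CH2=NMe2+ I−, −78 → 23 °C; pH 7 buffer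
Reagents that add atoms: N,N-dimethylmethyleneiminium iodide, C=[N+](C)C.[I-]; trimethylsilyl trifluoromethanesulfonate (silyl groups in 17 and 18 only), C[Si](C)(C)OS(=O)(=O)C(F)(F)F
Why: Soft double enolisation gives the only possible 1,3-bis(silyloxy)diene (C12 is quaternary, so the second enolisation must go to C18), and such dienes, like β-diketone dianions, react with electrophiles at the terminal carbon, so the Mannich reaction with the preformed iminium salt puts C19 on C18 and not on the more acidic C10; limited silyl triflate and low temperature keep the ring D enone from γ-deprotonation at C17, and the unselectively formed C18 centre is erased in step 12.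

Step 12
Reactants: 19 C18 dimethylaminomethyl β-diketone; 20 4-hydroxy-5,6-dimethyl-2H-pyran-2-one
Product: 23 tetracyclic vinylogous ester (rings A–D; O8–C9=C10–C11=O; 12R, 17R, 18R; C12 OSiEt3), via methylene diketone 21 (not isolated), via open Michael adduct 22 (not isolated)
Conditions: 20 (1.5 equiv), toluene, 90 °C; then PPTS (10 mol %), 4 Å MS, 90 °C
Reagents that add atoms: none
Why: On heating, the β-amino ketone loses dimethylamine to the C18-methylene diketone, which is trapped at C19 by C3 of the hydroxypyranone (Michael addition of a vinylogous acid, as in warfarin-type additions), and acid-catalysed cyclodehydration of the pyranone 4-OH onto the C9 carbonyl (six-membered; C11 would need an eight-membered ring) gives the conjugated vinylogous ester, in which C18 equilibrates through the dienol to the epimer with C19 and the C17 methyl both pseudo-equatorial (trans, 18R).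

Step 13
Reactants: 23 tetracyclic vinylogous ester
Product: 26 target CNP0525404.1 (9S,10R,12R,17R,18R), via epoxide 24 (not isolated), via silyl ether 25 (not isolated)
Conditions: DMDO (1.3 equiv), acetone/CH2Cl2, −40 → 0 °C; then 48 % aq. HF, MeCN/H2O, 0 → 23 °C
Reagents that add atoms: dimethyldioxirane, CC1(C)OO1; water, O
Why: Dimethyldioxirane epoxidises the C9=C10 bond of the cyclic β-alkoxy enone (as it does with chromones) from the face opposite the axial C12 silyloxy group, water opens the labile 2-alkoxy epoxide at the acetal-like C9 with inversion to give the trans-diaxial C9-OH/C10-OH pair (C9 being also the anomerically preferred, trans-fused hemiketal), and HF removes the silyl ether.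

**Compound list**

1 | 2,2-dimethylcyclopentane-1,3-dione | CC1(C)C(=O)CCC1=O | starting material
2 | lithium 5,5-dimethyl-4-oxocyclopent-1-en-1-olate | CC1(C)C(=O)CC=C1[O-].[Li+] | intermediate (not isolated)
3 | 3-[(tert-butyldimethylsilyl)oxy]-2,2-dimethylcyclopent-3-en-1-one | CC1(C)C(=O)CC=C1O[Si](C)(C)C(C)(C)C | intermediate
4 | (E)-but-2-enal | C/C=C/C=O | starting material
5 | (3R)-3-[(1R)-3,3-dimethyl-2,4-dioxocyclopentyl]butanal | O=CC[C@@H](C)[C@H]1CC(=O)C(C)(C)C1=O | intermediate
6 | allylboronic acid pinacol ester (2-allyl-4,4,5,5-tetramethyl-1,3,2-dioxaborolane) | C=CCB1OC(C)(C)C(C)(C)O1 | starting material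
7 | pinacol borate ester of 8 | C=CCC(OB1OC(C)(C)C(C)(C)O1)C[C@@H](C)[C@H]2CC(=O)C(C)(C)C2=O | intermediate (not isolated)
8 | (4R)-4-[(2R)-4-hydroxyhept-6-en-2-yl]-2,2-dimethylcyclopentane-1,3-dione, both C9 epimers | C=CCC(O)C[C@@H](C)[C@H]1CC(=O)C(C)(C)C1=O | intermediate
9 | (4R)-2,2-dimethyl-4-[(2R)-4-oxohept-6-en-2-yl]cyclopentane-1,3-dione | C=CCC(=O)C[C@@H](C)[C@H]1CC(=O)C(C)(C)C1=O | intermediate
10 | (4R)-4-[(2R)-1-(2-allyl-1,3-dioxolan-2-yl)propan-2-yl]-2,2-dimethylcyclopentane-1,3-dione | C=CCC1(OCCO1)C[C@@H](C)[C@H]2CC(=O)C(C)(C)C2=O | intermediate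
11 | 1,2,4-trioxolane (ozonide) of 10 | O1OC(CC2(OCCO2)C[C@@H](C)[C@H]3CC(=O)C(C)(C)C3=O)OC1 | intermediate (not isolated)
12 | 2-(2-{(2R)-2-[(1R)-3,3-dimethyl-2,4-dioxocyclopentyl]propyl}-1,3-dioxolan-2-yl)acetaldehyde | O=CCC1(OCCO1)C[C@@H](C)[C@H]2CC(=O)C(C)(C)C2=O | intermediate (key-step precursor)
13 | (3aR,4R,8aR)-8a-hydroxy-1,1,4-trimethyldecahydroazulene-2,6,8-trione 6-(ethylene ketal), cis-fused (azulene C8a = C12, C3a = C13, C4 = C17, C6 = C9, C8 = C11) | C1COC2(O1)CC(=O)[C@@]3(O)[C@H](CC(=O)C3(C)C)[C@H](C)C2 | intermediate (key-step product)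
14 | C12 triethylsilyl ether of 13 | C1COC2(O1)CC(=O)[C@@]3(O[Si](CC)(CC)CC)[C@H](CC(=O)C3(C)C)[C@H](C)C2 | intermediate
15 | C13=C14 enone of 14 (C9 ethylene ketal, C11 and C15 ketones, 12R, 17R) | C1COC2(O1)CC(=O)[C@@]3(O[Si](CC)(CC)CC)C(=CC(=O)C3(C)C)[C@H](C)C2 | intermediate
16 | C9/C11 β-diketone (ring D enone, 12R OSiEt3, 17R), drawn as the diketo tautomer | O=C1CC(=O)[C@@]2(O[Si](CC)(CC)CC)C(=CC(=O)C2(C)C)[C@H](C)C1 | intermediate
17 | 1,3-bis(trimethylsilyloxy)diene C18=C9(OSiMe3)–C10=C11(OSiMe3) of 16 | C1=C(O[Si](C)(C)C)C=C(O[Si](C)(C)C)[C@@]2(O[Si](CC)(CC)CC)C(=CC(=O)C2(C)C)[C@@H]1C | intermediate (not isolated)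
18 | C18 dimethylaminomethyl C9 ketone with C10=C11 trimethylsilyl enol ether | CN(C)CC1C(=O)C=C(O[Si](C)(C)C)[C@@]2(O[Si](CC)(CC)CC)C(=CC(=O)C2(C)C)[C@@H]1C | intermediate (not isolated)
19 | C18 dimethylaminomethyl C9/C11 β-diketone, both C18 epimers | CN(C)CC1C(=O)CC(=O)[C@@]2(O[Si](CC)(CC)CC)C(=CC(=O)C2(C)C)[C@@H]1C | intermediate
20 | 4-hydroxy-5,6-dimethyl-2H-pyran-2-one | Cc1oc(=O)cc(O)c1C | starting material
21 | C18 methylene C9/C11 β-diketone | C=C1C(=O)CC(=O)[C@@]2(O[Si](CC)(CC)CC)C(=CC(=O)C2(C)C)[C@@H]1C | intermediate (not isolated)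
22 | open Michael adduct: C19 bonded to pyranone C3, free pyranone 4-OH, C9/C11 β-diketone | Cc1oc(=O)c(CC2C(=O)CC(=O)[C@@]3(O[Si](CC)(CC)CC)C(=CC(=O)C3(C)C)[C@@H]2C)c(O)c1C | intermediate (not isolated)
23 | tetracyclic vinylogous ester (rings A–D, O8–C9=C10–C11=O, 12R OSiEt3, 17R, 18R) | Cc1oc(=O)c2c(c1C)OC1=CC(=O)[C@@]3(O[Si](CC)(CC)CC)C(=CC(=O)C3(C)C)[C@H](C)[C@H]1C2 | intermediate
24 | (9R,10R)-9,10-epoxide of 23, oxygen anti to the C12 silyloxy group | Cc1oc(=O)c2c(c1C)O[C@]13O[C@@H]3C(=O)[C@@]4(O[Si](CC)(CC)CC)C(=CC(=O)C4(C)C)[C@H](C)[C@H]1C2 | intermediate (not isolated)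
25 | C12 triethylsilyl ether of the target | Cc1oc(=O)c2c(c1C)O[C@]1(O)[C@H](O)C(=O)[C@@]3(O[Si](CC)(CC)CC)C(=CC(=O)C3(C)C)[C@H](C)[C@H]1C2 | intermediate (not isolated)
26 | CNP0525404.1, (9S,10R,12R,17R,18R) | Cc1oc(=O)c2c(c1C)O[C@]1(O)[C@H](O)C(=O)[C@@]3(O)C(=CC(=O)C3(C)C)[C@H](C)[C@H]1C2 | target

**Step count and risks**

Total steps: 13. Longest linear sequence: 13 steps (from 1).

Steps most likely to fail:

1. Step 7 (key step). The seven-membered closure may be slow, so that base-mediated six-ring aldol cyclisation (C10 or C13 enolate), homo-benzoin coupling or β-elimination of the ketal overtake it, or C13 epimerises before closure and the cis-fusion relay then gives the wrong C12 configuration. Fallback, from 12 back to 13: the same C11–C12 bond is made reductively instead of by umpolung. Samarium diiodide (SmI2, 2.2 equiv, tBuOH, THF, −78 °C) reduces the aldehyde first and the C11 ketyl adds to the C12 carbonyl on the same tether-defined face to give the C11,C12-diol F1. Parikh–Doering oxidation (SO3·pyridine, DMSO, iPr2NEt) of its only secondary alcohol returns 13.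

2. Step 13. Oxygen transfer may occur with poor facial selectivity (attack syn to the C12 silyloxy group), or the pyranone ring may be over-oxidised when the push–pull C9=C10 bond reacts slowly. Fallback, from 23 back to 26: control of C10 is moved from kinetics to equilibrium. The oxidation, hydration and desilylation are run at low conversion of dioxirane, and the C10 epimer of the target F2 that wrong-face attack delivers is not discarded. C10 lies between the C11 ketone and the C9 hemiketal, so F2 is equilibrated through the ring-opened 2-hydroxy-1,3-diketone (Et3N cat., CH2Cl2/MeOH, argon); 26 is separated and F2 is recycled.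

3. Step 2. The syn/anti selectivity at C13 in the C–C bond formation may be poor (or C13 may epimerise afterwards), and the cis-fusion relay of step 7 would turn this into the wrong C12 configuration. Fallback, from 3 and 4 back to 5: C13 is set by equilibration and recycling instead of kinetic control, while C17 is still set by the catalyst. The C13 epimer of the aldehyde F3 is separated from 5 and re-equilibrated at C13 (Et3N, MeCN, 40 °C; C13–H is α to the C12 ketone, C17 is untouched) to a near-equal mixture, which is separated again so that the material converges on 5.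

Further compounds
F1 | step 7 | C11,C12-diol of the cis-fused hydroazulene (C9 ethylene ketal, C15 ketone, either C11 epimer) | C1COC2(O1)CC(O)[C@@]3(O)[C@H](CC(=O)C3(C)C)[C@H](C)C2
F2 | step 13 | C10 epimer of the target, (9S,10S,12R,17R,18R) | Cc1oc(=O)c2c(c1C)O[C@]1(O)[C@@H](O)C(=O)[C@@]3(O)C(=CC(=O)C3(C)C)[C@H](C)[C@H]1C2
F3 | step 2 | (3R)-3-[(1S)-3,3-dimethyl-2,4-dioxocyclopentyl]butanal | O=CC[C@@H](C)[C@@H]1CC(=O)C(C)(C)C1=O
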